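The cyclopentane ring of the hydroazulene (C1, C2, C3, C3a, C8a; azulene numbering) is cut into the three-carbon unit C1–C8a–C3a and the two-carbon unit C2–C3. Because C4 carries oxygen, C1 can be tied to C3a as a cyclopropane conjugated to a C4 ketone, that is, a bicyclo[5.1.0]octenone. Single-electron opening of this strained bond and radical relay with 3-methylbut-1-yne form C1–C2 and C3–C3a in one operation; a double-bond shift then gives a dienone whose only stereocentre is C8a. From C8a, reagent-controlled C4 reduction, hydroxyl-directed epoxidation of C3=C3a and a stereospecific 1,2-hydride shift set the trans ring fusion and both carbinols.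

Key step: step 8

Remark on the chemistry: atom labels C1–C8a follow the azulene numbering of the target. The sense of induction of the dirhodium carboxamidate in step 2 is assumed; the mirror-image catalyst is used if it proves opposite.

Step 1
Reactants: 1 3-methylbut-3-en-1-ol; 2 glyoxylic acid chloride p-toluenesulfonylhydrazone
Product: 4 3-methylbut-3-en-1-yl diazoacetate, via hydrazone ester 3 (not isolated)
Conditions: PhNMe2, CH2Cl2, 0 °C; then Et3N, 0 °C to rt
Reagents that add atoms: none
Why: O-acylation by the acid chloride followed by triethylamine-induced loss of p-toluenesulfinate from the tosylhydrazone (Bamford–Stevens-type diazo formation) should give the diazoacetate; no stereocentre is formed.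

Step 2
Reactants: 4 3-methylbut-3-en-1-yl diazoacetate
Product: 5 (1R,6R)-6-methyl-3-oxabicyclo[4.1.0]heptan-2-one
Conditions: dirhodium tetrakis[methyl (5S)-2-oxopyrrolidine-5-carboxylate] Rh2(5S-MEPY)4 (1 mol%), CH2Cl2, reflux, slow addition
Reagents that add atoms: none
Why: Intramolecular cyclopropanation of the rhodium carbene onto the 1,1-disubstituted alkene closes the cyclopropane-fused δ-lactone; the chiral carboxamidate ligands select the alkene face and so set the quaternary centre (future C8a), the cis relationship to the adjacent CH being enforced by the bicycle.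

Step 3
Reactants: 5 (1R,6R)-6-methyl-3-oxabicyclo[4.1.0]heptan-2-one
Product: 6 (1R,2R)-2-(2-hydroxyethyl)-N-methoxy-N,2-dimethylcyclopropane-1-carboxamide
Conditions: MeNH(OMe)·HCl, AlMe3, CH2Cl2, 0 °C to rt
Reagents that add atoms: N,O-dimethylhydroxylamine hydrochloride, CNOC.Cl
Why: Aluminium amide aminolysis of the lactone (Weinreb amide formation) should open the ring without touching the cyclopropane stereocentres.

Step 4
Reactants: 6 (1R,2R)-2-(2-hydroxyethyl)-N-methoxy-N,2-dimethylcyclopropane-1-carboxamide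
Product: 7 (1R,2R)-N-methoxy-N,2-dimethyl-2-(2-oxoethyl)cyclopropane-1-carboxamide
Conditions: Dess–Martin periodinane, CH2Cl2, 0 °C to rt
Reagents that add atoms: none
Why: Dess–Martin oxidation of the primary alcohol should stop at the aldehyde; the Weinreb amide and the cyclopropane are inert.

Step 5
Reactants: 7 (1R,2R)-N-methoxy-N,2-dimethyl-2-(2-oxoethyl)cyclopropane-1-carboxamide
Product: 8 (1R,2S)-N-methoxy-N,2-dimethyl-2-(prop-2-en-1-yl)cyclopropane-1-carboxamide
Conditions: Ph3PCH3Br, KOtBu, THF, 0 °C
Reagents that add atoms: methyltriphenylphosphonium bromide, C[P+](c1ccccc1)(c1ccccc1)c1ccccc1.[Br-]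
Why: Wittig methylenation of the aldehyde should give the allyl side chain (future C8 and C7); no stereocentre is affected.

Step 6
Reactants: 8 (1R,2S)-N-methoxy-N,2-dimethyl-2-(prop-2-en-1-yl)cyclopropane-1-carboxamide
Product: 9 3-methyl-1-[(1R,2S)-2-methyl-2-(prop-2-en-1-yl)cyclopropyl]but-3-en-1-one
Conditions: 2-methylallylmagnesium chloride, THF, −78 °C; aqueous NH4Cl quench at −78 °C
Reagents that add atoms: 2-methylallylmagnesium chloride, CC(=C)C[Mg]Cl
Why: Grignard addition to the Weinreb amide stops at the chelated tetrahedral intermediate and should release the β,γ-unsaturated ketone on cold quench, before the alkene can move into conjugation.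

Step 7
Reactants: 9 3-methyl-1-[(1R,2S)-2-methyl-2-(prop-2-en-1-yl)cyclopropyl]but-3-en-1-one
Product: 10 (1R,7S)-4,7-dimethylbicyclo[5.1.0]oct-4-en-2-one
Conditions: second-generation Grubbs catalyst RuCl2(H2IMes)(PCy3)(=CHPh) (5 mol%), CH2Cl2, 40 °C
Reagents that add atoms: none
Why: Ring-closing metathesis of the cis-disposed allyl and 2-methylallyl chains should close the seven-membered ring with its trisubstituted alkene (future C6=C7); the cis-1,2-disubstituted cyclopropane holds the two chains together.

Step 8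
Reactants: 10 (1R,7S)-4,7-dimethylbicyclo[5.1.0]oct-4-en-2-one; 11 3-methylbut-1-yne
Product: 13 (8aR)-6,8a-dimethyl-3-(propan-2-yl)-1,2,8,8a-tetrahydroazulen-4(5H)-one, via cis-fused enone 12 (not isolated)
Conditions: SmI2 (20 mol%), Sm metal (20 mol%), 11 (5 equiv), THF, 55 °C, sealed tube; then DBU (20 mol%), 0 °C
Reagents that add atoms: none
Why: Samarium diiodide transfers one electron to the ketone and the ketyl opens the exo cyclopropane bond C1–C8 of 10, the bond best aligned with the ketyl orbital in the bicycle, giving a trivalent samarium enolate and a primary radical at C8. This radical adds to the terminal alkyne carbon (new azulene bond C1–C2) and the vinyl radical closes the five-membered ring by 5-exo-trig attack on the enolate carbon (new bond C3–C3a), after which the ketyl returns the electron to samarium (radical relay). The closest known reaction type is the SmI2-catalysed formal [3+2] cycloaddition of alkyl cyclopropyl ketones with alkynes. The ring-fusion centre C3a must form cis, because the tether reaches only the face of C8a that carries the CH2, but it is deliberately erased when DBU moves the C2=C3 bond into conjugation, so C8a remains the only stereocentre. The step needs exo rather than endo ring opening (secured by orbital overlap in the bicycle despite the tertiary alternative), addition at the unsubstituted alkyne terminus, and migration of the cyclopentene bond towards the tetrasubstituted enone in preference to the C6=C7 bond (catalytic base, low temperature).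

Step 9
Reactants: 13 (8aR)-6,8a-dimethyl-3-(propan-2-yl)-1,2,8,8a-tetrahydroazulen-4(5H)-one
Product: 14 (4R,8aR)-6,8a-dimethyl-3-(propan-2-yl)-1,2,4,5,8,8a-hexahydroazulen-4-ol
Conditions: (S)-2-methyl-CBS-oxazaborolidine (20 mol%), catecholborane, toluene, −78 °C
Reagents that add atoms: none
Why: Corey–Bakshi–Shibata reduction, in which the oxazaborolidine binds the ketone anti to the fully substituted alkenyl side and should deliver hydride to one carbonyl face, setting C4 as R (hydroxyl cis to the C8a methyl); catecholborane leaves both alkenes untouched.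

Step 10
Reactants: 14 (4R,8aR)-6,8a-dimethyl-3-(propan-2-yl)-1,2,4,5,8,8a-hexahydroazulen-4-ol
Product: 15 (3R,3aS,4R,8aR)-3,3a-epoxy-6,8a-dimethyl-3-(propan-2-yl)-1,2,3,3a,4,5,8,8a-octahydroazulen-4-ol
Conditions: VO(acac)2 (5 mol%), tBuOOH, CH2Cl2, 0 °C
Reagents that add atoms: tert-butyl hydroperoxide, CC(C)(C)OO
Why: Vanadium-catalysed hydroxyl-directed epoxidation: allylic 1,3-strain with the isopropyl group keeps C4–H in the alkene plane, so the vanadate ester should deliver oxygen to the C3=C3a face that bears the hydroxyl (the face of the C8a methyl), while the merely homoallylic C6=C7 alkene reacts far more slowly.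

Step 11
Reactants: 15 (3R,3aS,4R,8aR)-3,3a-epoxy-6,8a-dimethyl-3-(propan-2-yl)-1,2,3,3a,4,5,8,8a-octahydroazulen-4-ol
Product: 16 (3R,3aR,8aR)-3-hydroxy-6,8a-dimethyl-3-(propan-2-yl)-1,2,3,3a,8,8a-hexahydroazulen-4(5H)-one
Conditions: ZnBr2 (20 mol%), CH2Cl2, −20 °C to 0 °C
Reagents that add atoms: none
Why: Semipinacol rearrangement of the 2,3-epoxy alcohol: zinc bound to the syn hydroxyl and epoxide oxygen weakens the C3a–O bond, and the C4 hydrogen, anti-periplanar to it, should migrate with inversion at C3a while C4 becomes the ketone, which places C3a–H trans to the C8a methyl (trans ring fusion) and leaves the C3 oxygen as the tertiary alcohol cis to that methyl.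

Step 12
Reactants: 16 (3R,3aR,8aR)-3-hydroxy-6,8a-dimethyl-3-(propan-2-yl)-1,2,3,3a,8,8a-hexahydroazulen-4(5H)-one
Product: 17 (3R,3aS,4R,8aR)-6,8a-dimethyl-3-(propan-2-yl)-1,2,3,3a,4,5,8,8a-octahydroazulene-3,4-diol
Conditions: NaBH4, MeOH/THF, −40 °C
Reagents that add atoms: none
Why: Borohydride reduction of the ketone: the C8a methyl, held syn to C4 by the trans ring fusion, blocks one carbonyl face, so hydride should enter from the side of C3a–H and give the 4R alcohol with both oxygens cis to the methyl.

Step 13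
Reactants: 17 (3R,3aS,4R,8aR)-6,8a-dimethyl-3-(propan-2-yl)-1,2,3,3a,4,5,8,8a-octahydroazulene-3,4-diol; 18 4-acetoxybenzoyl chloride
Product: 19 (3R,3aS,4R,8aR)-3-hydroxy-6,8a-dimethyl-3-(propan-2-yl)-1,2,3,3a,4,5,8,8a-octahydroazulen-4-yl 4-(acetyloxy)benzoate
Conditions: Et3N, DMAP (10 mol%), CH2Cl2, 0 °C to rt
Reagents that add atoms: none
Why: DMAP-catalysed acyl transfer should esterify the secondary C4 hydroxyl only, the tertiary C3 hydroxyl being too hindered; no stereocentre is touched.

Step 14
Reactants: 19 (3R,3aS,4R,8aR)-3-hydroxy-6,8a-dimethyl-3-(propan-2-yl)-1,2,3,3a,4,5,8,8a-octahydroazulen-4-yl 4-(acetyloxy)benzoate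
Product: 20 (3R,3aS,4R,8aR)-3-hydroxy-6,8a-dimethyl-3-(propan-2-yl)-1,2,3,3a,4,5,8,8a-octahydroazulen-4-yl 4-hydroxybenzoate
Conditions: K2CO3 (20 mol%), MeOH, 0 °C
Reagents that add atoms: none
Why: Methanolysis of the phenolic acetate, far more electrophilic than the hindered secondary benzoate, should release the phenol without ester exchange at C4.

Compound list
1 | 3-methylbut-3-en-1-ol | CC(=C)CCO | starting material
2 | glyoxylic acid chloride p-toluenesulfonylhydrazone | Cc1ccc(cc1)S(=O)(=O)NN=CC(Cl)=O | starting material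
3 | 3-methylbut-3-en-1-yl 2-(2-tosylhydrazinylidene)acetate | CC(=C)CCOC(=O)C=NNS(=O)(=O)c1ccc(C)cc1 | intermediate
4 | 3-methylbut-3-en-1-yl diazoacetate | CC(=C)CCOC(=O)C=[N+]=[N-] | intermediate
5 | (1R,6R)-6-methyl-3-oxabicyclo[4.1.0]heptan-2-one | O=C1OCC[C@@]2(C)C[C@@H]12 | intermediate
6 | (1R,2R)-2-(2-hydroxyethyl)-N-methoxy-N,2-dimethylcyclopropane-1-carboxamide | OCC[C@@]1(C)C[C@H]1C(=O)N(C)OC | intermediate
7 | (1R,2R)-N-methoxy-N,2-dimethyl-2-(2-oxoethyl)cyclopropane-1-carboxamide | O=CC[C@@]1(C)C[C@H]1C(=O)N(C)OC | intermediate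
8 | (1R,2S)-N-methoxy-N,2-dimethyl-2-(prop-2-en-1-yl)cyclopropane-1-carboxamide | C=CC[C@@]1(C)C[C@H]1C(=O)N(C)OC | intermediate
9 | 3-methyl-1-[(1R,2S)-2-methyl-2-(prop-2-en-1-yl)cyclopropyl]but-3-en-1-one | C=CC[C@@]1(C)C[C@H]1C(=O)CC(C)=C | intermediate
10 | (1R,7S)-4,7-dimethylbicyclo[5.1.0]oct-4-en-2-one | CC1=CC[C@@]2(C)C[C@H]2C(=O)C1 | intermediate
11 | 3-methylbut-1-yne | CC(C)C#C | starting material
12 | (3aS,8aS)-6,8a-dimethyl-3-(propan-2-yl)-3a,5,8,8a-tetrahydroazulen-4(1H)-one | CC1=CC[C@@]2(C)CC=C(C(C)C)[C@H]2C(=O)C1 | intermediate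
13 | (8aR)-6,8a-dimethyl-3-(propan-2-yl)-1,2,8,8a-tetrahydroazulen-4(5H)-one | CC1=CC[C@@]2(C)CCC(C(C)C)=C2C(=O)C1 | intermediate
14 | (4R,8aR)-6,8a-dimethyl-3-(propan-2-yl)-1,2,4,5,8,8a-hexahydroazulen-4-ol | CC1=CC[C@@]2(C)CCC(C(C)C)=C2[C@H](O)C1 | intermediate
15 | (3R,3aS,4R,8aR)-3,3a-epoxy-6,8a-dimethyl-3-(propan-2-yl)-1,2,3,3a,4,5,8,8a-octahydroazulen-4-ol | CC1=CC[C@@]2(C)CC[C@]3(C(C)C)O[C@@]32[C@H](O)C1 | intermediate
16 | (3R,3aR,8aR)-3-hydroxy-6,8a-dimethyl-3-(propan-2-yl)-1,2,3,3a,8,8a-hexahydroazulen-4(5H)-one | CC1=CC[C@@]2(C)CC[C@@](O)(C(C)C)[C@@H]2C(=O)C1 | intermediate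
17 | (3R,3aS,4R,8aR)-6,8a-dimethyl-3-(propan-2-yl)-1,2,3,3a,4,5,8,8a-octahydroazulene-3,4-diol | CC1=CC[C@@]2(C)CC[C@@](O)(C(C)C)[C@@H]2[C@H](O)C1 | intermediate
18 | 4-acetoxybenzoyl chloride | CC(=O)Oc1ccc(cc1)C(Cl)=O | starting material
19 | (3R,3aS,4R,8aR)-3-hydroxy-6,8a-dimethyl-3-(propan-2-yl)-1,2,3,3a,4,5,8,8a-octahydroazulen-4-yl 4-(acetyloxy)benzoate | CC1=CC[C@@]2(C)CC[C@@](O)(C(C)C)[C@@H]2[C@H](OC(=O)c2ccc(OC(C)=O)cc2)C1 | intermediate
20 | (3R,3aS,4R,8aR)-3-hydroxy-6,8a-dimethyl-3-(propan-2-yl)-1,2,3,3a,4,5,8,8a-octahydroazulen-4-yl 4-hydroxybenzoate | CC1=CC[C@@]2(C)CC[C@@](O)(C(C)C)[C@@H]2[C@H](OC(=O)c2ccc(O)cc2)C1 | target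

Total step count: 14. Longest linear sequence: 14 steps (1 to 20).

Steps most likely to fail

Step 8. The primary radical may be trapped too slowly by the unactivated alkyne, so that back electron transfer and hydrogen abstraction from THF win. The base may also pull the C6=C7 bond into conjugation during the double-bond shift. The fallback sets out from 10 and comes back at 13; it replaces the alkyne and the isomerisation by an alkene annulation followed by oxidation and dehydration. 3-Methylbutan-2-one is converted with LDA and PhNTf2 into 3-methylbut-1-en-2-yl trifluoromethanesulfonate F1. PdCl2(PPh3)2-catalysed borylation with B2pin2 and KOPh then gives 4,4,5,5-tetramethyl-2-(3-methylbut-1-en-2-yl)-1,3,2-dioxaborolane F2, a faster radical trap whose α-boryl radical is not reduced by SmI2. The same samarium relay with 10 should give the cis-fused boryl ketone F3. Oxidation with NaBO3·4H2O gives the ketol F4, and Burgess dehydration should give 13 without any base-mediated isomerisation.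

Step 11. The Lewis acid may ionise the C3–O bond instead (elimination), or the ring carbon C5 may migrate in place of hydride (ring contraction). The fallback sets out from 15 and comes back at 16. Dess–Martin oxidation gives (3R,3aR,8aR)-3,3a-epoxy-6,8a-dimethyl-3-(propan-2-yl)-1,2,3,3a,8,8a-hexahydroazulen-4(5H)-one F5. SmI2 (2.2 equiv) with MeOH in THF at −78 °C then cleaves the C3a–O bond regiospecifically (reductive opening of an α,β-epoxy ketone). Protonation of the chelated enolate should give 16, the hydrogen-bonded trans-fused ketol being expected to be the more stable epimer.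

Step 12. Facial selectivity may be poor, with hydride adding syn to the angular methyl. The fallback sets out from 16 and comes back at 19. If reduction delivers mainly (3R,3aS,4S,8aR)-6,8a-dimethyl-3-(propan-2-yl)-1,2,3,3a,4,5,8,8a-octahydroazulene-3,4-diol F6, this diol is esterified with 4-acetoxybenzoic acid under Mitsunobu conditions (PPh3, DIAD, THF). The Mitsunobu reaction inverts C4 and should give 19 directly.

Further compounds
F1 | step 8 | 3-methylbut-1-en-2-yl trifluoromethanesulfonate | CC(C)C(=C)OS(=O)(=O)C(F)(F)F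
F2 | step 8 | 4,4,5,5-tetramethyl-2-(3-methylbut-1-en-2-yl)-1,3,2-dioxaborolane | CC(C)C(=C)B1OC(C)(C)C(C)(C)O1
F3 | step 8 | cis-fused 6,8a-dimethyl-3-(propan-2-yl)-3-(4,4,5,5-tetramethyl-1,3,2-dioxaborolan-2-yl)-1,2,3,3a,8,8a-hexahydroazulen-4(5H)-one (C3 epimers) | CC1=CC[C@@]2(C)CCC(C(C)C)(B3OC(C)(C)C(C)(C)O3)[C@H]2C(=O)C1
F4 | step 8 | cis-fused 3-hydroxy-6,8a-dimethyl-3-(propan-2-yl)-1,2,3,3a,8,8a-hexahydroazulen-4(5H)-one (C3 epimers) | CC1=CC[C@@]2(C)CCC(O)(C(C)C)[C@H]2C(=O)C1
F5 | step 11 | (3R,3aR,8aR)-3,3a-epoxy-6,8a-dimethyl-3-(propan-2-yl)-1,2,3,3a,8,8a-hexahydroazulen-4(5H)-one | CC1=CC[C@@]2(C)CC[C@]3(C(C)C)O[C@@]32C(=O)C1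
F6 | step 12 | (3R,3aS,4S,8aR)-6,8a-dimethyl-3-(propan-2-yl)-1,2,3,3a,4,5,8,8a-octahydroazulene-3,4-diol | CC1=CC[C@@]2(C)CC[C@@](O)(C(C)C)[C@@H]2[C@@H](O)C1
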